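**Retrosynthetic overview**
- The target comes from its 5-O-methyl, 3'-O-methoxymethyl (MOM) ether by chelation-controlled demethylation and acetal cleavage in one flask.
- Key disconnection, C3–C4: the ring A aldehyde carbon is used as an acyl anion (carbene-derived) and attacks the aldehyde carbon that becomes C3. This intramolecular crossed benzoin closes ring C and sets C2 and C3 together by dynamic kinetic resolution of a racemic dialdehyde.
- O1–C2: the dialdehyde comes from a ring A salicylaldehyde and a racemic α-bromo arylacetate (ring B), followed by reduction to the diol and double oxidation.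
- C6–prenyl: a para-Claisen–Cope shift of the prenyl ether of 2-hydroxy-4,6-dimethoxybenzaldehyde places the prenyl group and frees exactly the phenol that becomes O1.
- Ring order: rings A and B are bought as aromatics; ring C is the only ring built and is closed in the benzoin step.

Assumption: the (5aR,10bS) antipode of the aminoindanol-derived triazolium salt is taken as the one that gives (2R,3R); if a first small run shows the opposite sense, its mirror image is used and nothing else changes.

**Step 1**
Reactants: 1 2-hydroxy-4,6-dimethoxybenzaldehyde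
Product: 2 2,4-dimethoxy-6-[(3-methylbut-2-en-1-yl)oxy]benzaldehyde
Conditions: prenyl bromide, K2CO3, acetone, reflux
Reagents that add atoms: prenyl bromide (1-bromo-3-methylbut-2-ene), CC(C)=CCBr
Why: Williamson ether synthesis on the only free phenol, which places the prenyl group on the oxygen that later becomes O1.

**Step 2**
Reactants: 2 2,4-dimethoxy-6-[(3-methylbut-2-en-1-yl)oxy]benzaldehyde
Product: 5 6-hydroxy-2,4-dimethoxy-3-(3-methylbut-2-en-1-yl)benzaldehyde, via ortho-dienone 3 (not isolated), via para-dienone 4 (not isolated)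
Conditions: PhNEt2, 200 °C, sealed tube, argon
Reagents that add atoms: none
Why: Aromatic Claisen rearrangement followed by Cope rearrangement and enolisation (para-Claisen–Cope): one ortho carbon carries the formyl group and the tertiary allyl group at the other is expected to move on to the para carbon between the two methoxy groups faster than it tautomerises, so an unbranched prenyl group arrives para to the released phenol, as in the closely related 2-prenyloxy-4,6-dialkoxyacetophenones.

**Step 3**
Reactants: 6 (3-hydroxy-4-methoxyphenyl)acetic acid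
Product: 7 methoxymethyl [4-methoxy-3-(methoxymethoxy)phenyl]acetate
Conditions: MOMCl (2.5 equiv), i-Pr2NEt, CH2Cl2, 0 °C → rt
Reagents that add atoms: chloromethyl methyl ether (MOMCl), COCCl
Why: One-pot O-alkylation of phenoxide and carboxylate (MOM protection) gives a base-stable aryl MOM ether and an ester that step 6 can reduce.

**Step 4**
Reactants: 7 methoxymethyl [4-methoxy-3-(methoxymethoxy)phenyl]acetate
Product: 9 racemic methoxymethyl bromo[4-methoxy-3-(methoxymethoxy)phenyl]acetate, via lithium enolate 8 (not isolated)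
Conditions: LiN(SiMe3)2, THF, −78 °C; then NBS, −78 °C; NH4Cl quench; used crude
Reagents that add atoms: N-bromosuccinimide (NBS), O=C1CCC(=O)N1Br
Why: Enolate α-bromination: the benzylic α-CH is deprotonated at −78 °C and the enolate is halogenated by NBS faster than NBS can attack the electron-rich arene; the new stereocentre is racemic, which is what step 8 needs.

**Step 5**
Reactants: 5 6-hydroxy-2,4-dimethoxy-3-(3-methylbut-2-en-1-yl)benzaldehyde; 9 racemic methoxymethyl bromo[4-methoxy-3-(methoxymethoxy)phenyl]acetate
Product: 10 racemic methoxymethyl [2-formyl-3,5-dimethoxy-4-(3-methylbut-2-en-1-yl)phenoxy][4-methoxy-3-(methoxymethoxy)phenyl]acetate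
Conditions: K2CO3 (1.2 equiv), acetone, 0 °C → rt
Reagents that add atoms: none
Why: Williamson etherification (SN2 at an activated benzylic α-bromo ester) by the salicylaldehyde phenoxide forms the O1–C2 bond under carbonate conditions mild enough to keep aldol closure on to the formyl group slow.

**Step 6**
Reactants: 10 racemic methoxymethyl [2-formyl-3,5-dimethoxy-4-(3-methylbut-2-en-1-yl)phenoxy][4-methoxy-3-(methoxymethoxy)phenyl]acetate
Product: 11 racemic 2-[2-(hydroxymethyl)-3,5-dimethoxy-4-(3-methylbut-2-en-1-yl)phenoxy]-2-[4-methoxy-3-(methoxymethoxy)phenyl]ethan-1-ol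
Conditions: LiAlH4, THF, 0 °C; H2O/NaOH work-up
Reagents that add atoms: none
Why: Hydride reduction of both the aryl aldehyde and the ester gives a stable diol, because the ester cannot be taken to the aldehyde selectively beside the aryl aldehyde; the aryl MOM ether, the benzylic aryl ether and the prenyl group are inert.

**Step 7**
Reactants: 11 racemic 2-[2-(hydroxymethyl)-3,5-dimethoxy-4-(3-methylbut-2-en-1-yl)phenoxy]-2-[4-methoxy-3-(methoxymethoxy)phenyl]ethan-1-ol
Product: 12 racemic 6-{1-[4-methoxy-3-(methoxymethoxy)phenyl]-2-oxoethoxy}-2,4-dimethoxy-3-(3-methylbut-2-en-1-yl)benzaldehyde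
Conditions: Dess–Martin periodinane (2.5 equiv), pyridine, CH2Cl2, 0 °C → rt; used at once
Reagents that add atoms: none
Why: Dess–Martin oxidation of both primary alcohols under buffered, non-basic conditions gives the dialdehyde without base-promoted aldol side reactions and leaves the alkene and the electron-rich arenes untouched.

**Step 8**
Reactants: 12 racemic 6-{1-[4-methoxy-3-(methoxymethoxy)phenyl]-2-oxoethoxy}-2,4-dimethoxy-3-(3-methylbut-2-en-1-yl)benzaldehyde
Product: 13 (2R,3R)-3-hydroxy-5,7-dimethoxy-2-[4-methoxy-3-(methoxymethoxy)phenyl]-6-(3-methylbut-2-en-1-yl)-2,3-dihydro-4H-chromen-4-one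
Conditions: (5aR,10bS)-2-(pentafluorophenyl)-5a,10b-dihydro-4H,6H-indeno[2,1-b][1,2,4]triazolo[4,3-d][1,4]oxazin-2-ium tetrafluoroborate (10 mol%), i-Pr2NEt (1 equiv), 4 Å molecular sieves, toluene, rt
Reagents that add atoms: none
Why: Proposed new method: the carbene adds to the ring A aldehyde to give a Breslow-type acyl anion equivalent (the α-branched α-aryloxy aldehyde is a poor acyl donor but a strongly activated acceptor), which attacks the neighbouring aldehyde in a 6-exo intramolecular crossed benzoin reaction that forms C3–C4 and ring C; because C2 of 12 is benzylic, oxygen-bearing and α to the aldehyde it should racemise through its enol under i-Pr2NEt faster than it cyclises, so the chiral carbene fixes the face of attack at C3 while the ring B aryl group prefers a pseudo-equatorial place in the chair-like transition state, which channels both enantiomers of 12 into the trans (2R,3R) ketol by dynamic kinetic resolution; the closest known reactions are the enantioselective carbene-catalysed aldehyde–ketone benzoin cyclisations to 3-hydroxychroman-4-ones and carbene-catalysed cross-benzoin reactions of aromatic aldehydes with α-heteroatom-substituted aldehydes.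

**Step 9**
Reactants: 13 (2R,3R)-3-hydroxy-5,7-dimethoxy-2-[4-methoxy-3-(methoxymethoxy)phenyl]-6-(3-methylbut-2-en-1-yl)-2,3-dihydro-4H-chromen-4-one
Product: 15 (2R,3R)-3,5-dihydroxy-2-(3-hydroxy-4-methoxyphenyl)-7-methoxy-6-(3-methylbut-2-en-1-yl)-2,3-dihydro-4H-chromen-4-one (the target), via C5 phenol 14 (not isolated)
Conditions: MgI2·OEt2 (5 equiv), THF, 60 °C; then 3 M HCl, MeOH, 40 °C
Reagents that add atoms: none
Why: Chelation-controlled ether cleavage, in which magnesium held between the C4 carbonyl and O5 activates only that methyl group for SN2 attack by iodide (a method that spares prenyl groups and unchelated methyl ethers), followed by acid-catalysed methanolysis of the MOM acetal; neither stereocentre is touched and trans is also the thermodynamic arrangement.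

**Compound list**
1 | 2-hydroxy-4,6-dimethoxybenzaldehyde | COc1cc(O)c(C=O)c(OC)c1 | starting material
2 | 2,4-dimethoxy-6-[(3-methylbut-2-en-1-yl)oxy]benzaldehyde | COc1cc(OCC=C(C)C)c(C=O)c(OC)c1 | intermediate
3 | 2,4-dimethoxy-5-(2-methylbut-3-en-2-yl)-6-oxocyclohexa-1,3-diene-1-carbaldehyde (ortho-dienone, racemic, not isolated) | O=CC1=C(OC)C=C(OC)C(C(C)(C)C=C)C1=O | intermediate
4 | 2,4-dimethoxy-3-(3-methylbut-2-en-1-yl)-6-oxocyclohexa-1,4-diene-1-carbaldehyde (para-dienone, not isolated) | O=CC1=C(OC)C(CC=C(C)C)C(OC)=CC1=O | intermediate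
5 | 6-hydroxy-2,4-dimethoxy-3-(3-methylbut-2-en-1-yl)benzaldehyde | COc1cc(O)c(C=O)c(OC)c1CC=C(C)C | intermediate
6 | (3-hydroxy-4-methoxyphenyl)acetic acid | COc1ccc(CC(=O)O)cc1O | starting material
7 | methoxymethyl [4-methoxy-3-(methoxymethoxy)phenyl]acetate | COCOC(=O)Cc1ccc(OC)c(OCOC)c1 | intermediate
8 | lithium enolate of 7 (not isolated) | [Li+].[O-]C(OCOC)=Cc1ccc(OC)c(OCOC)c1 | intermediate
9 | racemic methoxymethyl bromo[4-methoxy-3-(methoxymethoxy)phenyl]acetate | COCOC(=O)C(Br)c1ccc(OC)c(OCOC)c1 | intermediate
10 | racemic methoxymethyl [2-formyl-3,5-dimethoxy-4-(3-methylbut-2-en-1-yl)phenoxy][4-methoxy-3-(methoxymethoxy)phenyl]acetate | COCOC(=O)C(Oc1cc(OC)c(CC=C(C)C)c(OC)c1C=O)c1ccc(OC)c(OCOC)c1 | intermediate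
11 | racemic 2-[2-(hydroxymethyl)-3,5-dimethoxy-4-(3-methylbut-2-en-1-yl)phenoxy]-2-[4-methoxy-3-(methoxymethoxy)phenyl]ethan-1-ol | OCC(Oc1cc(OC)c(CC=C(C)C)c(OC)c1CO)c1ccc(OC)c(OCOC)c1 | intermediate
12 | racemic 6-{1-[4-methoxy-3-(methoxymethoxy)phenyl]-2-oxoethoxy}-2,4-dimethoxy-3-(3-methylbut-2-en-1-yl)benzaldehyde | O=CC(Oc1cc(OC)c(CC=C(C)C)c(OC)c1C=O)c1ccc(OC)c(OCOC)c1 | intermediate
13 | (2R,3R)-3-hydroxy-5,7-dimethoxy-2-[4-methoxy-3-(methoxymethoxy)phenyl]-6-(3-methylbut-2-en-1-yl)-2,3-dihydro-4H-chromen-4-one | COc1ccc([C@H]2Oc3cc(OC)c(CC=C(C)C)c(OC)c3C(=O)[C@@H]2O)cc1OCOC | intermediate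
14 | (2R,3R)-3,5-dihydroxy-7-methoxy-2-[4-methoxy-3-(methoxymethoxy)phenyl]-6-(3-methylbut-2-en-1-yl)-2,3-dihydro-4H-chromen-4-one (not isolated) | COc1ccc([C@H]2Oc3cc(OC)c(CC=C(C)C)c(O)c3C(=O)[C@@H]2O)cc1OCOC | intermediate
15 | (2R,3R)-3,5-dihydroxy-2-(3-hydroxy-4-methoxyphenyl)-7-methoxy-6-(3-methylbut-2-en-1-yl)-2,3-dihydro-4H-chromen-4-one | COc1ccc([C@H]2Oc3cc(OC)c(CC=C(C)C)c(O)c3C(=O)[C@@H]2O)cc1O | target

**Step count**
Total: 9 steps. Longest linear sequence: 7 steps (1, 2, 5, 6, 7, 8, 9 from compound 1; equally 3, 4, 5, 6, 7, 8, 9 from compound 6).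

**Steps most likely to fail**

Step 8 (benzoin cyclisation with dynamic kinetic resolution). This step is untested on such a substrate. The likely failure modes are:
- carbene addition to the aliphatic aldehyde followed by β-loss of the ring A phenoxide (internal redox to an aryl ester);
- 5-exo aldol attack of the enol on the ring A aldehyde;
- the doubly ortho-substituted aldehyde being a sluggish acyl donor;
- low enantiomeric excess.

Fallback: set out from 12 and give up catalyst control. A small achiral carbene (3-benzyl-5-(2-hydroxyethyl)-4-methylthiazolium chloride, Et3N, dioxane, 60 °C) closes ring C and the amine equilibrates C3, giving racemic trans-(2R*,3R*)-3-hydroxy-5,7-dimethoxy-2-[4-methoxy-3-(methoxymethoxy)phenyl]-6-(3-methylbut-2-en-1-yl)-2,3-dihydro-4H-chromen-4-one F1. The enantiomers are separated by preparative chromatography on a chiral stationary phase (amylose tris(3,5-dimethylphenylcarbamate), supercritical CO2/MeOH). The (2R,3R) half is 13, where the route is rejoined.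

Step 2 (para-Claisen–Cope shift). The competing outcomes are enolisation of the ortho-dienone to the branched 1,1-dimethylallyl phenol, and loss of the formyl group at 200 °C.

Fallback: set out from 1 and install the prenyl group by cross-coupling instead of a sigmatropic shift.
- Silylation (i-Pr3SiCl, imidazole, DMF) gives 2,4-dimethoxy-6-[(triisopropylsilyl)oxy]benzaldehyde F2.
- NBS in MeCN at 0 °C brominates the position between the two methoxy groups, because the other free position is shielded by the silyl ether, giving 3-bromo-2,4-dimethoxy-6-[(triisopropylsilyl)oxy]benzaldehyde F3.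
- Suzuki–Miyaura coupling with prenylboronic acid pinacol ester (Pd(OAc)2, a bulky biarylphosphine chosen for linear selectivity, K3PO4, THF/H2O, 40 °C) gives 2,4-dimethoxy-3-(3-methylbut-2-en-1-yl)-6-[(triisopropylsilyl)oxy]benzaldehyde F4.
- Bu4NF/AcOH in THF removes the silyl group and returns to the route at 5.

Step 4 (α-bromination). The risks are proton exchange leading to dibromide, and solvolysis of the very labile p-alkoxybenzylic bromide 9 before it is used.

Fallback: set out from 7 and form the O1–C2 bond by Mitsunobu reaction instead of halide displacement.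
- KN(SiMe3)2 in THF at −78 °C gives the potassium enolate of 7 F5.
- Oxidation with 2-(phenylsulfonyl)-3-phenyloxaziridine gives racemic methoxymethyl hydroxy[4-methoxy-3-(methoxymethoxy)phenyl]acetate F6.
- Coupling with phenol 5 (PPh3, diisopropyl azodicarboxylate, THF, 0 °C → rt) is neutral and avoids any aldol closure; it returns to the route at 10.

**Further compounds**
F1 | step 8 | racemic trans-(2R*,3R*)-3-hydroxy-5,7-dimethoxy-2-[4-methoxy-3-(methoxymethoxy)phenyl]-6-(3-methylbut-2-en-1-yl)-2,3-dihydro-4H-chromen-4-one | COc1ccc([C@H]2Oc3cc(OC)c(CC=C(C)C)c(OC)c3C(=O)[C@@H]2O)cc1OCOC.COc1ccc([C@@H]2Oc3cc(OC)c(CC=C(C)C)c(OC)c3C(=O)[C@H]2O)cc1OCOC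
F2 | step 2 | 2,4-dimethoxy-6-[(triisopropylsilyl)oxy]benzaldehyde | COc1cc(O[Si](C(C)C)(C(C)C)C(C)C)c(C=O)c(OC)c1
F3 | step 2 | 3-bromo-2,4-dimethoxy-6-[(triisopropylsilyl)oxy]benzaldehyde | COc1cc(O[Si](C(C)C)(C(C)C)C(C)C)c(C=O)c(OC)c1Br
F4 | step 2 | 2,4-dimethoxy-3-(3-methylbut-2-en-1-yl)-6-[(triisopropylsilyl)oxy]benzaldehyde | COc1cc(O[Si](C(C)C)(C(C)C)C(C)C)c(C=O)c(OC)c1CC=C(C)C
F5 | step 4 | potassium enolate of 7 | [K+].[O-]C(OCOC)=Cc1ccc(OC)c(OCOC)c1
F6 | step 4 | racemic methoxymethyl hydroxy[4-methoxy-3-(methoxymethoxy)phenyl]acetate | COCOC(=O)C(O)c1ccc(OC)c(OCOC)c1
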